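**Retrosynthetic overview**
- Last disconnection (key step): both benzenoid C–Br bonds (C5 and C6) are made at the very end by one regioconvergent twofold C–H bromination of 2-bromo-1-methylindole-3-carbaldehyde. The usual plan (a pre-brominated 5,6-dibromoindole, then N-methylation, Vilsmeier formylation and C2 bromination) is avoided.
- N–CH3: N-methylation of 2-bromo-1H-indole-3-carbaldehyde, done only after C3 is blocked.
- C2–Br and C3–CHO together: one-pot Vilsmeier–Haack–Arnold bromoformylation of commercial indolin-2-one.
- Ring order: no ring is built. The benzo-fused lactam is bought, its five-membered ring is aromatized to the indole in the first step, and the benzene ring is functionalized last.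

Assumption: the target has no stereocenter and no stereogenic axis (it is achiral), so the "single enantiomer" is the compound itself and no stereocontrol is needed.

**Step 1**
Reactants: 1 indolin-2-one
Product: 4 2-bromo-1H-indole-3-carbaldehyde, via enaminone 2 (not isolated), via iminium bromide 3 (not isolated)
Conditions: POBr3 (2.5 equiv), DMF (3 equiv), CH2Cl2, 0 °C then reflux; then ice-water, rt
Reagents that add atoms: N,N-dimethylformamide (DMF) CN(C)C=O; phosphorus oxybromide (POBr3) O=P(Br)(Br)Br; water O
Why: Vilsmeier–Haack–Arnold haloformylation of a lactam, in which the bromoiminium reagent from DMF and POBr3 condenses at the acidic C3 methylene to give enaminone 2, whose vinylogous-amide oxygen is phosphorylated and replaced by bromide with aromatization to iminium 3, which water hydrolyses to the aldehyde, so C2–Br and C3–CHO arise in one operation and no stereocenter is formed.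

**Step 2**
Reactants: 4 2-bromo-1H-indole-3-carbaldehyde
Product: 5 2-bromo-1-methyl-1H-indole-3-carbaldehyde
Conditions: MeI (1.5 equiv), K2CO3 (2 equiv), DMF, 0 °C to rt
Reagents that add atoms: iodomethane CI
Why: SN2 N-alkylation of an indole N–H that the 3-formyl and 2-bromo groups make acidic enough for K2CO3; C3 is already fully substituted so the C-alkylation that troubles oxindoles cannot occur, the mild base at room temperature leaves the activated C2–Br bond untouched, and no stereocenter is formed.

**Step 3**
Reactants: 5 2-bromo-1-methyl-1H-indole-3-carbaldehyde
Product: 8 2,5,6-tribromo-1-methyl-1H-indole-3-carbaldehyde, via C5-monobromide 6 (not isolated), via C6-monobromide 7 (not isolated)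
Conditions: Br2 (2.2 equiv), AcOH, rt to 40 °C, dark
Reagents that add atoms: bromine BrBr
Why: Twofold electrophilic aromatic bromination in which the 2-bromo and 3-formyl groups shut down the pyrrole ring, N1 activates C5 (para) and the C2=C3 vinylogous path activates C6, C4 and C7 are shielded by the peri formyl and N-methyl groups, and each monobromide (6 or 7) takes its second bromine ortho to the first at the other activated site, so both paths converge on the 5,6-dibromide as in the known Br2/AcOH 5,6-dibromination of 3-acylindoles; no stereocenter is formed.

**Compound list**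
1 | indolin-2-one (oxindole), achiral | O=C1Cc2ccccc2N1 | starting material
2 | 3-[(dimethylamino)methylidene]indolin-2-one (enaminone; E/Z mixture, geometry is lost in the next event) | CN(C)C=C1C(=O)Nc2ccccc12 | intermediate
3 | N-[(2-bromo-1H-indol-3-yl)methylidene]-N-methylmethanaminium bromide | C[N+](C)=Cc1c(Br)[nH]c2ccccc12.[Br-] | intermediate
4 | 2-bromo-1H-indole-3-carbaldehyde, achiral | O=Cc1c(Br)[nH]c2ccccc12 | intermediate
5 | 2-bromo-1-methyl-1H-indole-3-carbaldehyde, achiral | Cn1c(Br)c(C=O)c2ccccc21 | intermediate
6 | 2,5-dibromo-1-methyl-1H-indole-3-carbaldehyde, achiral | Cn1c(Br)c(C=O)c2cc(Br)ccc21 | intermediate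
7 | 2,6-dibromo-1-methyl-1H-indole-3-carbaldehyde, achiral | Cn1c(Br)c(C=O)c2ccc(Br)cc21 | intermediate
8 | 2,5,6-tribromo-1-methyl-1H-indole-3-carbaldehyde, achiral | Cn1c(Br)c(C=O)c2cc(Br)c(Br)cc21 | target

**Totals**
Total step count: 3. Longest linear sequence: 3.

**Steps most likely to fail, with fallbacks**

Step 3 (highest risk). The double bromination may stall at the 6/7 mixture, or give 5,7- or 4,6-dibromo isomers. The fallback replaces the first bromination by a nitro/Sandmeyer relay. It sets out from 5. Nitration in concentrated H2SO4 (KNO3, 0 °C) should go to C6, because the O-protonated vinylogous amide directs there, as in nitrations of 3-acylindoles in strong acid. This gives 2-bromo-1-methyl-6-nitro-1H-indole-3-carbaldehyde F1. Fe/NH4Cl (EtOH–H2O, 70 °C) reduces it to 6-amino-2-bromo-1-methyl-1H-indole-3-carbaldehyde F2. t-BuONO and CuBr2 in MeCN (0 to 50 °C) convert the amine, through 2-bromo-3-formyl-1-methyl-1H-indole-6-diazonium bromide F3, into the 6-bromide. That is compound 7, now isolated and regiochemically pure, and the route is rejoined at 7. One equivalent of Br2 in AcOH then has a single well-directed site (C5, para to N1 and ortho to the C6 bromine) and gives 8.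

Step 1. The one-pot bromoformylation of the N–H lactam may give tar or incomplete exchange of C=O for C–Br. The fallback separates the two events and sets out from 1. POBr3 alone (1,2-dichloroethane, reflux) gives 2-bromo-1H-indole F4 by deoxybromination and aromatization. This unstable bromide is formylated at once at C3 by an ordinary Vilsmeier–Haack reaction (DMF/POBr3, CH2Cl2, 0 °C, then water). POBr3 is kept so that no chloride can exchange with the C2 bromide. The reaction passes through iminium 3, and the route is rejoined at 4.

Step 2 (lowest risk). Base-mediated methylation of 4 could be spoiled by nucleophilic displacement of the activated C2 bromide. The fallback installs the methyl group before the C–Br bond exists and sets out from 1. Condensation with DMF dimethyl acetal (toluene, 100 °C) gives enaminone 2, this time isolated. NaH/MeI (THF, 0 °C) methylates its lactam nitrogen, and C3 is blocked so no C-methylation can occur. This gives 3-[(dimethylamino)methylidene]-1-methylindolin-2-one F5. POBr3 (CH2Cl2, reflux) converts it into N-[(2-bromo-1-methyl-1H-indol-3-yl)methylidene]-N-methylmethanaminium bromide F6. Water hydrolyses this to 5, where the route is rejoined (4 is bypassed).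

**Further compounds**
F1 | step 3 | 2-bromo-1-methyl-6-nitro-1H-indole-3-carbaldehyde | Cn1c(Br)c(C=O)c2ccc([N+](=O)[O-])cc21
F2 | step 3 | 6-amino-2-bromo-1-methyl-1H-indole-3-carbaldehyde | Cn1c(Br)c(C=O)c2ccc(N)cc21
F3 | step 3 | 2-bromo-3-formyl-1-methyl-1H-indole-6-diazonium bromide | Cn1c(Br)c(C=O)c2ccc([N+]#N)cc21.[Br-]
F4 | step 1 | 2-bromo-1H-indole | Brc1cc2ccccc2[nH]1
F5 | step 2 | 3-[(dimethylamino)methylidene]-1-methylindolin-2-one | CN(C)C=C1C(=O)N(C)c2ccccc12
F6 | step 2 | N-[(2-bromo-1-methyl-1H-indol-3-yl)methylidene]-N-methylmethanaminium bromide | C[N+](C)=Cc1c(Br)n(C)c2ccccc12.[Br-]
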